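**Strategy**

Everything rests on cutting the bond between the carboxyl carbon and the enol ether carbon that is bonded to O3 of ring A (the central cinnamoyl ring) and doubly bonded to the CH carrying ring B. Because this carbon bears an oxygen, it can be drawn from trichloroethylene as the oxygen-bearing C–Cl carbon of an aryl (E)-1,2-dichlorovinyl ether, whose aryloxy/chlorine cis geometry is the one the target needs. A single palladium alkoxycarbonylation with 4-methoxybenzyl alcohol turns that C–Cl bond into the protected carboxyl and leaves a β-chloroacrylate for ring B. The precursor is 3,4-dihydroxybenzaldehyde with PMB on O4 and the dichlorovinyl group on O3.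

Key step: step 3

Remarks on the chemistry:
- Protecting groups: 4-methoxybenzyl (PMB) is the only protecting group, on all five phenols and both carboxyl groups. The alcohol captured in the key step is therefore also the carboxyl protecting group, and one acidolysis ends the route. PMB is chosen for O4 of ring A over an acetal-type group because its selective installation on the 4-OH under bicarbonate/iodide conditions is well established and because it releases no formaldehyde beside free catechols in the last step.
- Formyl group: it is left free in the precursor, since it is inert to the carbonylation and is needed directly for the later olefination.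
- Assumption: (R)-danshensu is used as the free acid. 4-Methoxybenzyl chloride, B2pin2 and diethylphosphonoacetic acid are taken as commercial.
- Handling: dichloroacetylene in step 2 is generated and consumed in solution under argon and is never isolated or concentrated.

**Route**

Step 1
Reactants: 1 3,4-dihydroxybenzaldehyde
Product: 2 3-hydroxy-4-[(4-methoxybenzyl)oxy]benzaldehyde
Conditions: PMBCl (1.2 equiv), NaHCO3 (1.5 equiv), NaI (0.3 equiv), DMF, 40 °C
Reagents that add atoms: 4-methoxybenzyl chloride, COc1ccc(CCl)cc1
Why: Williamson ether synthesis under bicarbonate control, in which only the 4-OH (made more acidic by the para formyl group) is ionised by NaHCO3, so the 4-methoxybenzyl iodide formed in situ alkylates O4 and leaves the 3-OH free.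

Step 2
Reactants: 2 3-hydroxy-4-[(4-methoxybenzyl)oxy]benzaldehyde; 3 trichloroethylene
Product: 5 3-{[(E)-1,2-dichlorovinyl]oxy}-4-[(4-methoxybenzyl)oxy]benzaldehyde, via dichloroacetylene 4 (not isolated)
Conditions: trichloroethylene (1.5 equiv), K2CO3 (2 equiv), DMF, 70 °C, argon
Reagents that add atoms: none
Why: K2CO3 dehydrochlorinates trichloroethylene to dichloroacetylene, the ring A phenoxide adds to it and protonation occurs anti (nucleophilic trans-hydroalkoxylation of a haloalkyne), giving the (E)-1,2-dichlorovinyl ether with the aryloxy group cis to the distal chlorine, while the aldehyde and the PMB ether are inert to carbonate in DMF.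

Step 3
Reactants: 5 3-{[(E)-1,2-dichlorovinyl]oxy}-4-[(4-methoxybenzyl)oxy]benzaldehyde; 6 4-methoxybenzyl alcohol
Product: 7 4-methoxybenzyl (Z)-3-chloro-2-{5-formyl-2-[(4-methoxybenzyl)oxy]phenoxy}acrylate
Conditions: Pd(OAc)2 (5 mol %), DPEphos (7.5 mol %), CO (1 atm), 4-methoxybenzyl alcohol (1.1 equiv), iPr2NEt (2 equiv), toluene, 70 °C
Reagents that add atoms: carbon monoxide, [C-]#[O+]
Why: Proposed new method: zerovalent palladium, formed in situ from Pd(OAc)2 and DPEphos, should insert into the C–Cl bond of the vinyl carbon that also carries the ring A oxygen, CO should insert to give the acylpalladium species, and 4-methoxybenzyl alcohol with iPr2NEt should release the ester and regenerate the catalyst. The closest known reactions are the site-selective Suzuki–Miyaura coupling of aryl (E)-1,2-dichlorovinyl ethers at this same oxygen-bearing carbon with a DPEphos-ligated catalyst and the palladium-catalysed alkoxycarbonylation of vinyl and aryl chlorides. No ring is closed and no stereocentre is formed, the only new skeletal bond being the one between the vinyl carbon and the carboxyl carbon. The step needs site selectivity between the two C–Cl bonds, which the geminal aryloxy oxygen secures by making its own C–Cl bond the more electron-poor and more readily inserted one, and it needs retention of the alkene geometry, which oxidative addition, CO insertion and alcoholysis at an sp2 carbon all provide, so the aryloxy group and the remaining chlorine stay cis. Over-reaction at the newly formed β-chloroacrylate (second carbonylation, chloride displacement by the alcohol, or palladation of ring A at C2–H with closure to a benzofuran) is held back by near-stoichiometric alcohol, a hindered amine in place of carbonate or carboxylate bases, atmospheric CO pressure and a moderate temperature. β-Chloride elimination from the vinylpalladium intermediate is disfavoured because palladium and the remaining chlorine are trans.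

Step 4
Reactants: 8 4-bromocatechol
Product: 9 4-bromo-1,2-bis[(4-methoxybenzyl)oxy]benzene
Conditions: PMBCl (2.3 equiv), K2CO3 (3 equiv), KI (cat.), DMF, 50 °C, argon
Reagents that add atoms: 4-methoxybenzyl chloride, COc1ccc(CCl)cc1
Why: Twofold Williamson ether synthesis of the catechol with a benzylic chloride under carbonate, the aryl bromide being inert.

Step 5
Reactants: 9 4-bromo-1,2-bis[(4-methoxybenzyl)oxy]benzene
Product: 10 2-{3,4-bis[(4-methoxybenzyl)oxy]phenyl}-4,4,5,5-tetramethyl-1,3,2-dioxaborolane
Conditions: B2pin2 (1.2 equiv), PdCl2(dppf) (3 mol %), KOAc (3 equiv), 1,4-dioxane, 90 °C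
Reagents that add atoms: bis(pinacolato)diboron, CC1(C)OB(OC1(C)C)B1OC(C)(C)C(C)(C)O1
Why: Miyaura borylation, in which oxidative addition of the aryl bromide to zerovalent palladium, acetate-assisted transmetallation with B2pin2 and reductive elimination give the pinacol boronate without touching the benzylic ethers.

Step 6
Reactants: 7 4-methoxybenzyl (Z)-3-chloro-2-{5-formyl-2-[(4-methoxybenzyl)oxy]phenoxy}acrylate; 10 2-{3,4-bis[(4-methoxybenzyl)oxy]phenyl}-4,4,5,5-tetramethyl-1,3,2-dioxaborolane
Product: 11 4-methoxybenzyl (Z)-3-{3,4-bis[(4-methoxybenzyl)oxy]phenyl}-2-{5-formyl-2-[(4-methoxybenzyl)oxy]phenoxy}acrylate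
Conditions: Pd(OAc)2 (5 mol %), SPhos (10 mol %), K3PO4 (2 equiv), toluene/H2O (10:1), 60 °C
Reagents that add atoms: none
Why: Suzuki–Miyaura coupling in which the β-chloroacrylate C–Cl bond is activated toward oxidative addition by the conjugated ester and transmetallation and reductive elimination proceed with retention of the alkene geometry, so ring B ends cis to the ring A oxygen ((Z)-alkene) while the aldehyde and the PMB ester survive the mild phosphate base.

Step 7
Reactants: 12 (R)-3-(3,4-dihydroxyphenyl)lactic acid (danshensu)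
Product: 13 4-methoxybenzyl (R)-3-{3,4-bis[(4-methoxybenzyl)oxy]phenyl}-2-hydroxypropanoate
Conditions: PMBCl (3.3 equiv), K2CO3 (3.5 equiv), KI (cat.), DMF, rt, argon
Reagents that add atoms: 4-methoxybenzyl chloride, COc1ccc(CCl)cc1
Why: Williamson-type O-alkylation of the carboxylate and both phenoxides under K2CO3, which does not ionise the secondary alcohol, so the 2-OH stays free and the stereocentre, which takes no part, keeps its (R) configuration.

Step 8
Reactants: 13 4-methoxybenzyl (R)-3-{3,4-bis[(4-methoxybenzyl)oxy]phenyl}-2-hydroxypropanoate; 14 diethylphosphonoacetic acid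
Product: 15 4-methoxybenzyl (R)-3-{3,4-bis[(4-methoxybenzyl)oxy]phenyl}-2-{[2-(diethoxyphosphoryl)acetyl]oxy}propanoate
Conditions: DCC (1.4 equiv), DMAP (0.1 equiv), CH2Cl2, 0 °C to rt
Reagents that add atoms: none
Why: Steglich esterification in which the DCC-activated phosphonoacetic acid acylates the secondary alcohol under DMAP catalysis, and since the C–O bond at the stereocentre is not broken the (R) configuration is retained.

Step 9
Reactants: 11 4-methoxybenzyl (Z)-3-{3,4-bis[(4-methoxybenzyl)oxy]phenyl}-2-{5-formyl-2-[(4-methoxybenzyl)oxy]phenoxy}acrylate; 15 4-methoxybenzyl (R)-3-{3,4-bis[(4-methoxybenzyl)oxy]phenyl}-2-{[2-(diethoxyphosphoryl)acetyl]oxy}propanoate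
Product: 16 hepta-PMB salvianolic acid H, 4-methoxybenzyl (Z)-3-{3,4-bis[(4-methoxybenzyl)oxy]phenyl}-2-{5-[(E)-3-{[(R)-3-{3,4-bis[(4-methoxybenzyl)oxy]phenyl}-1-[(4-methoxybenzyl)oxy]-1-oxopropan-2-yl]oxy}-3-oxoprop-1-en-1-yl]-2-[(4-methoxybenzyl)oxy]phenoxy}acrylate
Conditions: 15 (1.2 equiv), LiCl (1.5 equiv), DBU (1.2 equiv), MeCN/THF, 0 °C to rt
Reagents that add atoms: none
Why: Horner–Wadsworth–Emmons olefination under mild LiCl/amine conditions, in which the lithium-chelated stabilised phosphonate anion adds reversibly to the aryl aldehyde and eliminates to the (E)-cinnamate, while the weak base leaves the α-acyloxy ester stereocentre and the enol ether untouched.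

Step 10
Reactants: 16 hepta-PMB salvianolic acid H
Product: 17 salvianolic acid H, (Z)-2-{5-[(E)-3-{[(R)-1-carboxy-2-(3,4-dihydroxyphenyl)ethyl]oxy}-3-oxoprop-1-en-1-yl]-2-hydroxyphenoxy}-3-(3,4-dihydroxyphenyl)acrylic acid
Conditions: TFA/CH2Cl2 (1:4), pentamethylbenzene (30 equiv), 0 °C to rt
Reagents that add atoms: none
Why: Acidolysis in which TFA ionises the five aryl PMB ethers and two PMB esters to the stabilised 4-methoxybenzyl cation, which pentamethylbenzene traps by Friedel–Crafts alkylation, while the electron-poor enol ether, the cinnamate, the lactate ester linkage and the stereocentre are not affected by anhydrous acid at low temperature.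

**Compound list**

1 | 3,4-dihydroxybenzaldehyde | O=Cc1ccc(O)c(O)c1 | starting material
2 | 3-hydroxy-4-[(4-methoxybenzyl)oxy]benzaldehyde | O=Cc1ccc(OCc2ccc(OC)cc2)c(O)c1 | intermediate
3 | trichloroethylene | ClC=C(Cl)Cl | starting material
4 | dichloroacetylene (not isolated) | ClC#CCl | intermediate
5 | 3-{[(E)-1,2-dichlorovinyl]oxy}-4-[(4-methoxybenzyl)oxy]benzaldehyde | O=Cc1ccc(OCc2ccc(OC)cc2)c(O/C(Cl)=C\Cl)c1 | intermediate
6 | 4-methoxybenzyl alcohol | COc1ccc(CO)cc1 | starting material
7 | 4-methoxybenzyl (Z)-3-chloro-2-{5-formyl-2-[(4-methoxybenzyl)oxy]phenoxy}acrylate | O=Cc1ccc(OCc2ccc(OC)cc2)c(O/C(=C\Cl)C(=O)OCc2ccc(OC)cc2)c1 | intermediate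
8 | 4-bromocatechol | Oc1ccc(Br)cc1O | starting material
9 | 4-bromo-1,2-bis[(4-methoxybenzyl)oxy]benzene | Brc1ccc(OCc2ccc(OC)cc2)c(OCc2ccc(OC)cc2)c1 | intermediate
10 | 2-{3,4-bis[(4-methoxybenzyl)oxy]phenyl}-4,4,5,5-tetramethyl-1,3,2-dioxaborolane | CC1(C)OB(OC1(C)C)c1ccc(OCc2ccc(OC)cc2)c(OCc2ccc(OC)cc2)c1 | intermediate
11 | 4-methoxybenzyl (Z)-3-{3,4-bis[(4-methoxybenzyl)oxy]phenyl}-2-{5-formyl-2-[(4-methoxybenzyl)oxy]phenoxy}acrylate | O=Cc1ccc(OCc2ccc(OC)cc2)c(O/C(=C\c2ccc(OCc3ccc(OC)cc3)c(OCc3ccc(OC)cc3)c2)C(=O)OCc2ccc(OC)cc2)c1 | intermediate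
12 | (R)-3-(3,4-dihydroxyphenyl)lactic acid (danshensu) | O[C@H](Cc1ccc(O)c(O)c1)C(=O)O | starting material
13 | 4-methoxybenzyl (R)-3-{3,4-bis[(4-methoxybenzyl)oxy]phenyl}-2-hydroxypropanoate | O[C@H](Cc1ccc(OCc2ccc(OC)cc2)c(OCc2ccc(OC)cc2)c1)C(=O)OCc1ccc(OC)cc1 | intermediate
14 | diethylphosphonoacetic acid | CCOP(=O)(CC(=O)O)OCC | starting material
15 | 4-methoxybenzyl (R)-3-{3,4-bis[(4-methoxybenzyl)oxy]phenyl}-2-{[2-(diethoxyphosphoryl)acetyl]oxy}propanoate | CCOP(=O)(CC(=O)O[C@H](Cc1ccc(OCc2ccc(OC)cc2)c(OCc2ccc(OC)cc2)c1)C(=O)OCc1ccc(OC)cc1)OCC | intermediate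
16 | hepta-PMB salvianolic acid H (ring A and ring B enol ether Z, cinnamate E, lactate carbon R) | O=C(/C=C/c1ccc(OCc2ccc(OC)cc2)c(O/C(=C\c2ccc(OCc3ccc(OC)cc3)c(OCc3ccc(OC)cc3)c2)C(=O)OCc2ccc(OC)cc2)c1)O[C@H](Cc1ccc(OCc2ccc(OC)cc2)c(OCc2ccc(OC)cc2)c1)C(=O)OCc1ccc(OC)cc1 | intermediate
17 | salvianolic acid H | O=C(/C=C/c1ccc(O)c(O/C(=C\c2ccc(O)c(O)c2)C(=O)O)c1)O[C@H](Cc1ccc(O)c(O)c1)C(=O)O | target

**Step count and risk**

Total step count: 10. Longest linear sequence: 6 (steps 1, 2, 3, 6, 9, 10).

Steps most likely to fail:

1. Step 3 (the labelled step). Oxidative addition may fail to discriminate between the two C–Cl bonds. The activated β-chloride of the product may also react further, by a second carbonylation, by displacement by the alcohol, or by palladation of ring A at C2–H with closure to a benzofuran, so that the monoester is lost. The fallback uses known chemistry, sets out from 2 (with 15, 14, 6 and 1 as partners) and returns at 16. The carboxyl is brought in already attached to the future enol ether carbon by carbenoid O–H insertion, and the enol ether double bond is then made by olefination. Aldehyde 2 is first olefinated with 15 (LiCl, DBU 2.2 equiv, MeCN, Horner–Wadsworth–Emmons) to give the ring A 3-hydroxycinnamate ester F1. Acid 14 is esterified with 6 (DCC, DMAP, CH2Cl2) to 4-methoxybenzyl diethylphosphonoacetate F2, and diazo transfer (4-acetamidobenzenesulfonyl azide, DBU, MeCN) gives 4-methoxybenzyl diazo(diethoxyphosphoryl)acetate F3. Rh2(OAc)4-catalysed O–H insertion of F3 into the phenol of F1 (toluene, 80 °C) should give the α-aryloxyphosphonoacetate F4, of which both epimers at the phosphonate carbon are usable. Horner–Wadsworth–Emmons reaction of F4 (LiCl, DBU) with 3,4-bis[(4-methoxybenzyl)oxy]benzaldehyde F5 (from 1, PMBCl, K2CO3, DMF) should then give 16 together with its enol ether (E) isomer. That isomer would be removed by chromatography or converted by iodine-catalysed equilibration toward the (Z) isomer, which is expected to be the more stable. Step 10 follows unchanged.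

2. Step 6. The basic aqueous medium may consume the β-chloroacrylate by addition–elimination or ester hydrolysis, the boronate may protodeboronate, or the vinylpalladium intermediate may attack ring A at C2–H and close a benzofuran faster than it transmetallates. The fallback sets out from 9 and 7 and returns at 11, replacing the Suzuki coupling by a base-free Stille coupling. Bromide 9 is converted by bromine–lithium exchange (n-BuLi, THF, −78 °C) and quenching with Bu3SnCl into tributyl{3,4-bis[(4-methoxybenzyl)oxy]phenyl}stannane F6. This is coupled with 7 under neutral conditions (Pd(PPh3)4, CuI cat., DMF, 60 °C) to give 11 with retention of the alkene geometry.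

3. Step 10. Seven 4-methoxybenzyl cations are released beside three electron-rich rings. C-benzylation of the liberated catechols, incomplete cleavage, or acid-promoted hydration or E/Z drift of the enol ether may therefore erode a product that is also the hardest compound of the route to purify. The fallback sets out from 11 and 13 and returns at 17. The acidolysis is moved to the two halves, and the last step becomes a protecting-group-free Knoevenagel–Doebner condensation. Aldehyde 11 is deprotected (TFA, pentamethylbenzene, CH2Cl2, 0 °C) to (Z)-3-(3,4-dihydroxyphenyl)-2-(5-formyl-2-hydroxyphenoxy)acrylic acid F7. Alcohol 13 is heated with Meldrum's acid (toluene, 90 °C) to give its hydrogen malonate F8, which the same acidolysis converts into (R)-2-[(carboxyacetyl)oxy]-3-(3,4-dihydroxyphenyl)propanoic acid F9. Condensation of F7 with F9 (pyridine, piperidine cat., 50 °C, argon) with loss of CO2 should give 17 directly as the (E)-cinnamate.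

Further compounds
F1 | step 3 | 4-methoxybenzyl (R)-3-{3,4-bis[(4-methoxybenzyl)oxy]phenyl}-2-{[(E)-3-{3-hydroxy-4-[(4-methoxybenzyl)oxy]phenyl}acryloyl]oxy}propanoate | O=C(/C=C/c1ccc(OCc2ccc(OC)cc2)c(O)c1)O[C@H](Cc1ccc(OCc2ccc(OC)cc2)c(OCc2ccc(OC)cc2)c1)C(=O)OCc1ccc(OC)cc1
F2 | step 3 | 4-methoxybenzyl 2-(diethoxyphosphoryl)acetate | CCOP(=O)(CC(=O)OCc1ccc(OC)cc1)OCC
F3 | step 3 | 4-methoxybenzyl 2-diazo-2-(diethoxyphosphoryl)acetate | CCOP(=O)(C(=[N+]=[N-])C(=O)OCc1ccc(OC)cc1)OCC
F4 | step 3 | 4-methoxybenzyl (R)-3-{3,4-bis[(4-methoxybenzyl)oxy]phenyl}-2-{[(E)-3-{3-[1-(diethoxyphosphoryl)-2-[(4-methoxybenzyl)oxy]-2-oxoethoxy]-4-[(4-methoxybenzyl)oxy]phenyl}acryloyl]oxy}propanoate (phosphonate carbon unspecified) | CCOP(=O)(C(Oc1cc(/C=C/C(=O)O[C@H](Cc2ccc(OCc3ccc(OC)cc3)c(OCc3ccc(OC)cc3)c2)C(=O)OCc2ccc(OC)cc2)ccc1OCc1ccc(OC)cc1)C(=O)OCc1ccc(OC)cc1)OCC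
F5 | step 3 | 3,4-bis[(4-methoxybenzyl)oxy]benzaldehyde | O=Cc1ccc(OCc2ccc(OC)cc2)c(OCc2ccc(OC)cc2)c1
F6 | step 6 | tributyl{3,4-bis[(4-methoxybenzyl)oxy]phenyl}stannane | CCCC[Sn](CCCC)(CCCC)c1ccc(OCc2ccc(OC)cc2)c(OCc2ccc(OC)cc2)c1
F7 | step 10 | (Z)-3-(3,4-dihydroxyphenyl)-2-(5-formyl-2-hydroxyphenoxy)acrylic acid | O=Cc1ccc(O)c(O/C(=C\c2ccc(O)c(O)c2)C(=O)O)c1
F8 | step 10 | 3-{[(R)-3-{3,4-bis[(4-methoxybenzyl)oxy]phenyl}-1-[(4-methoxybenzyl)oxy]-1-oxopropan-2-yl]oxy}-3-oxopropanoic acid | OC(=O)CC(=O)O[C@H](Cc1ccc(OCc2ccc(OC)cc2)c(OCc2ccc(OC)cc2)c1)C(=O)OCc1ccc(OC)cc1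
F9 | step 10 | (R)-2-[(carboxyacetyl)oxy]-3-(3,4-dihydroxyphenyl)propanoic acid | OC(=O)CC(=O)O[C@H](Cc1ccc(O)c(O)c1)C(=O)O
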